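**Assumption:** the target has no stereocentre (C2 of the indolin-3-one carries two identical indol-3-yl groups), so it is achiral and no stereocontrol is needed.

## Retrosynthetic overview

1. 5 ⇒ 4 + 1: the last C2–C3' bond comes from addition of indole C3 to the acyl-imine C=N of 2-(indol-3-yl)-3H-indol-3-one.
2. 4 ⇒ 3 (dehydrogenation across C2–H/N–H) ⇒ 2 + 1: the first C2–C3' bond comes from the same addition to the parent 3H-indol-3-one.
3. 2 ⇒ 1 + O2: C3 oxygenation of indole, the oxygenase event of the natural pathway.
4. All three disconnections are run as one aerobic flask operation on three molecules of indole, instead of stepwise arylation of a preformed isatin- or indoxyl-derived electrophile.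
5. Ring order: no ring is built. The three indole bicycles arrive intact; the only ring event is dearomatisation of one pyrrole ring to the indolin-3-one as the quaternary C2 is assembled.

## Route

Step 1
Reactants: 1 indole (first molecule, the one oxygenated at C3); 1 indole (second molecule, nucleophile); 1 indole (third molecule, nucleophile)
Product: 5 2,2-bis(1H-indol-3-yl)indolin-3-one, via 3H-indol-3-one 2 (not isolated), via 2-(1H-indol-3-yl)indolin-3-one 3 (not isolated), via 2-(1H-indol-3-yl)-3H-indol-3-one 4 (not isolated)
Conditions: CuCl (5 mol %), TEMPO (2,2,6,6-tetramethylpiperidin-1-oxyl, 5 mol %), PhCO2H (10 mol %), O2 (1 atm), MeCN (0.5 M in 1), 40 °C, 16 h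
Reagents that add atoms: indole (second molecule), c1ccc2[nH]ccc2c1; indole (third molecule), c1ccc2[nH]ccc2c1; dioxygen, O=O
Why: Biomimetic aerobic oxidative trimerisation of indole, in which the CuCl/TEMPO/O2 couple oxygenates C3 of one indole to the cyclic acyl imine 2, a second indole adds through C3 to its C=N (aza-Friedel–Crafts, Mannich-type addition) to give 3, the doubly activated C2–H of 3 is dehydrogenated by the same catalyst to the conjugated acyl imine 4, and a third indole adds to give 5, which has no C2–H left to oxidise and no stereocentre to set.

Overall equation: 3 C8H7N + 3/2 O2 → C24H17N3O + 2 H2O. Every carbon and nitrogen of 5 comes from the three indole molecules, and the ketone oxygen comes from O2.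

## Compound list

1 | indole (1H-indole) | c1ccc2[nH]ccc2c1 | starting material
2 | 3H-indol-3-one | O=C1C=Nc2ccccc12 | intermediate
3 | 2-(1H-indol-3-yl)indolin-3-one (racemic, transient; its stereocentre is erased in the next stage) | O=C1c2ccccc2NC1c1c[nH]c2ccccc12 | intermediate
4 | 2-(1H-indol-3-yl)-3H-indol-3-one | O=C1C(=Nc2ccccc12)c1c[nH]c2ccccc12 | intermediate
5 | 2,2-bis(1H-indol-3-yl)indolin-3-one (2,2-bis(3'-indolyl)indoxyl, achiral) | O=C1c2ccccc2NC1(c1c[nH]c2ccccc12)c1c[nH]c2ccccc12 | target

## Step count and risk

Total step count: 1.
Longest linear sequence: 1 step from indole.

**Steps most likely to fail.** The route has only step 1, so it is the only step that can be named. Its three weak points, in order of risk: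

- (a) Mono-oxygenation selectivity. The parent imine 2 and its indoxyl tautomer can dimerise to indigo or indirubin, or over-oxidise to isatin. Isatin then takes up two indoles at C3 to give trisindoline, an isomer of 5. Check the product by 13C NMR: 5 should show the ketone near 200 ppm and the quaternary C2 near 68 ppm, against roughly 179 and 53 ppm for trisindoline.
- (b) First capture. Unhindered 2 must be trapped by indole faster than it self-condenses, which is why the reaction is run concentrated.
- (c) Late-stage oxidation. The dehydrogenation of 3 to 4 must keep pace while the indole concentration falls; otherwise the remaining indole is over-oxidised and too little nucleophile is left for 4.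

**Fallback for step 1** (sets out from 1, comes back to the route at 4). The order of events is reversed: the first C–C bond is made without any oxidant, and oxygen is introduced only once C2 is blocked, so the unstable parent imine 2 never forms.

Indole 1 (two molecules) is dimerised with dry HCl in Et2O at 0 °C (Mannich-type addition of indole C3 to the 3H-indolium ion). After aqueous NH3 work-up this gives 2-(1H-indol-3-yl)indoline F1 (racemic). F1 is dehydrogenated over 10% Pd/C in refluxing xylene under N2 to 2-(1H-indol-3-yl)-1H-indole F2 (2,3'-biindole), which erases the stereocentre. F2 has a single free, electron-rich C3 flanked by the C2 substituent. It is oxygenated there with CuCl (10 mol %) and O2 in MeCN at room temperature, in the presence of 1 (1.5 equiv), and oxidises faster than indole itself. This gives 4, a stabilised, conjugated acyl imine, where the fallback rejoins the route. 4 takes up 1 as in the last stage of step 1 to give 5.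

## Further compounds

F1 | step 1 | 2-(1H-indol-3-yl)indoline (racemic) | c1ccc2c(c1)CC(N2)c1c[nH]c2ccccc12
F2 | step 1 | 2-(1H-indol-3-yl)-1H-indole (2,3'-biindole) | c1ccc2[nH]c(cc2c1)-c1c[nH]c2ccccc12
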